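**Retrosynthetic overview**
- The target is unmasked by O-demethylation of its methyl tetronate, whose exocyclic Z-alkene comes from dehydration of a β-hydroxy butenolide. That adduct is cut at the ring C5–side-chain C1 bond: an intermolecular (vinylogous) aldol between C5-lithiated 4-methoxy-3-methylfuran-2(5H)-one and the C20 furyl dienal (key step).
- The dienal is cut at C7–C8 of the diene: Suzuki–Miyaura coupling of an (E)-2-methylvinyl iodide (C1–C7, R centre) with an (E)-alkenylboronate (C8–C13 plus furan, S centre).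
- The vinyl iodide comes from carboalumination/iodination of a terminal alkyne built from (R)-2-methylpent-4-en-1-ol (Evans allylation, (S)-auxiliary).
- The boronate comes from alkyne hydroboration, Ohira–Bestmann homologation and a B-alkyl Suzuki coupling with 3-bromofuran on (S)-2-methylpent-4-en-1-ol (Evans allylation, (R)-auxiliary).
- Rings: the butenolide ring is closed first (step 1, from ethyl 2-methylacetoacetate) and carried as its methyl ether; the furan ring is bought in as 3-bromofuran (step 13); no ring is formed late.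

Assumption: aldol adduct 31 is carried on as a diastereomer mixture at its two new centres (both destroyed in step 22), so its SMILES leaves them undefined.

**Step 1**
Reactants: 1 ethyl 2-methyl-3-oxobutanoate
Product: 3 4-hydroxy-3-methylfuran-2(5H)-one (3-methyltetronic acid), via ethyl 4-bromo-2-methyl-3-oxobutanoate 2 (not isolated)
Conditions: Br2 (1.0 equiv), CHCl3, 0 °C to rt, 16 h; evaporate; neat, 120 °C, 2 h; recrystallise
Reagents that add atoms: none
Why: Bromination of the β-keto ester and HBr-mediated equilibration give the γ-bromo keto ester, whose ester carbonyl oxygen displaces bromide on heating with loss of the ethyl group (bromination/thermal lactonisation, the classical tetronic acid synthesis).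

**Step 2**
Reactants: 3 4-hydroxy-3-methylfuran-2(5H)-one
Product: 4 4-methoxy-3-methylfuran-2(5H)-one
Conditions: Me2SO4, K2CO3, acetone, reflux
Reagents that add atoms: dimethyl sulfate COS(=O)(=O)OC
Why: O-Alkylation of the vinylogous acid by the hard electrophile takes place on the 4-oxygen to give the vinylogous ester, which masks the acidic OH for the later C5 lithiation.

**Step 3**
Reactants: 5 (S)-4-benzyl-3-propionyloxazolidin-2-one
Product: 7 (S)-4-benzyl-3-[(R)-2-methylpent-4-enoyl]oxazolidin-2-one, via sodium Z-enolate of the imide 6 (not isolated)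
Conditions: NaN(SiMe3)2 (1.1 equiv), THF, −78 °C; allyl iodide (3 equiv), −78 to −45 °C
Reagents that add atoms: allyl iodide C=CCI
Why: Evans asymmetric alkylation, in which the chelated Z-enolate is allylated on the face opposite the benzyl group, sets the (R) methyl stereocentre (dr about 98:2, minor isomer removed by chromatography).

**Step 4**
Reactants: 7 (S)-4-benzyl-3-[(R)-2-methylpent-4-enoyl]oxazolidin-2-one
Product: 8 (R)-2-methylpent-4-en-1-ol
Conditions: LiBH4, H2O (1 equiv), Et2O, 0 °C; aq. NaOH work-up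
Reagents that add atoms: none
Why: Reductive cleavage of the imide by hydride attack at the exocyclic carbonyl releases the primary alcohol without touching the stereocentre or the alkene.

**Step 5**
Reactants: 8 (R)-2-methylpent-4-en-1-ol
Product: 9 (R)-tert-butyldimethyl[(2-methylpent-4-en-1-yl)oxy]silane
Conditions: TBSCl, imidazole, CH2Cl2, 0 °C to rt
Reagents that add atoms: tert-butyldimethylsilyl chloride CC(C)(C)[Si](C)(C)Cl
Why: Silyl ether protection of the unhindered primary alcohol gives a group that survives hydroboration, acetylide, AlMe3 and cross-coupling conditions and is later removed by fluoride.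

**Step 6**
Reactants: 9 (R)-tert-butyldimethyl[(2-methylpent-4-en-1-yl)oxy]silane
Product: 11 (R)-5-(tert-butyldimethylsilyloxy)-4-methylpentan-1-ol, via B-alkyl-9-BBN adduct 10 (not isolated)
Conditions: 9-BBN (1.3 equiv), THF, 0 °C to rt; then 3 M NaOH, 30% H2O2, 0 °C to rt
Reagents that add atoms: hydrogen peroxide OO
Why: Hydroboration–oxidation places boron on the terminal carbon (anti-Markovnikov) and alkaline peroxide converts the C–B bond into C–OH, leaving the silyl ether and remote stereocentre untouched.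

**Step 7**
Reactants: 11 (R)-5-(tert-butyldimethylsilyloxy)-4-methylpentan-1-ol
Product: 12 (R)-tert-butyl[(5-iodo-2-methylpentyl)oxy]dimethylsilane
Conditions: PPh3, I2, imidazole, CH2Cl2, 0 °C to rt
Reagents that add atoms: iodine II
Why: Appel-type iodination converts the primary alcohol into the iodide by SN2 displacement of the oxyphosphonium, with imidazole buffering the medium so the silyl ether survives.

**Step 8**
Reactants: 12 (R)-tert-butyl[(5-iodo-2-methylpentyl)oxy]dimethylsilane
Product: 13 (R)-tert-butyldimethyl[(2-methylhept-6-yn-1-yl)oxy]silane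
Conditions: LiC≡CH·H2NCH2CH2NH2 (2 equiv), DMSO, 10 °C to rt
Reagents that add atoms: lithium acetylide–ethylenediamine complex [Li+].[C-]#C.NCCN
Why: SN2 alkylation of the acetylide by the unhindered primary iodide in a dipolar aprotic solvent installs the terminal alkyne cleanly.

**Step 9**
Reactants: 13 (R)-tert-butyldimethyl[(2-methylhept-6-yn-1-yl)oxy]silane
Product: 15 tert-butyl{[(2R,6E)-7-iodo-2,6-dimethylhept-6-en-1-yl]oxy}dimethylsilane, via alkenyldimethylalane 14 (not isolated)
Conditions: AlMe3 (3 equiv), Cp2ZrCl2 (0.3 equiv), CH2Cl2, 0 °C to rt, 16 h; then I2, THF, −30 to 0 °C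
Reagents that add atoms: trimethylaluminium C[Al](C)C; iodine II
Why: Negishi zirconium-catalysed carboalumination adds methyl and aluminium syn across the terminal alkyne with aluminium at the terminus, and iodinolysis with retention gives the (E)-trisubstituted vinyl iodide.

**Step 10**
Reactants: 16 (R)-4-benzyl-3-propionyloxazolidin-2-one
Product: 18 (R)-4-benzyl-3-[(S)-2-methylpent-4-enoyl]oxazolidin-2-one, via sodium Z-enolate of the imide 17 (not isolated)
Conditions: NaN(SiMe3)2 (1.1 equiv), THF, −78 °C; allyl iodide (3 equiv), −78 to −45 °C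
Reagents that add atoms: allyl iodide C=CCI
Why: Evans asymmetric alkylation with the enantiomeric auxiliary delivers the allyl group to the opposite enolate face and so sets the (S) methyl stereocentre (dr about 98:2).

**Step 11**
Reactants: 18 (R)-4-benzyl-3-[(S)-2-methylpent-4-enoyl]oxazolidin-2-one
Product: 19 (S)-2-methylpent-4-en-1-ol
Conditions: LiBH4, H2O (1 equiv), Et2O, 0 °C; aq. NaOH work-up
Reagents that add atoms: none
Why: Reductive cleavage of the imide at the exocyclic carbonyl gives the primary alcohol with the stereocentre intact.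

**Step 12**
Reactants: 19 (S)-2-methylpent-4-en-1-ol
Product: 20 (S)-tert-butyldimethyl[(2-methylpent-4-en-1-yl)oxy]silane
Conditions: TBSCl, imidazole, CH2Cl2, 0 °C to rt
Reagents that add atoms: tert-butyldimethylsilyl chloride CC(C)(C)[Si](C)(C)Cl
Why: Silyl ether protection keeps the hydroxyl from consuming the borane and from interfering in the cross-coupling.

**Step 13**
Reactants: 20 (S)-tert-butyldimethyl[(2-methylpent-4-en-1-yl)oxy]silane
Product: 22 (S)-tert-butyl{[5-(furan-3-yl)-2-methylpentyl]oxy}dimethylsilane, via B-alkyl-9-BBN adduct 21 (not isolated)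
Conditions: 9-BBN (1.3 equiv), THF, 0 °C to rt; then 3-bromofuran (1.5 equiv), PdCl2(dppf) (5 mol%), 3 M aq. K3PO4, DMF, 60 °C
Reagents that add atoms: 3-bromofuran Brc1ccoc1
Why: B-alkyl Suzuki–Miyaura coupling, in which the primary alkylborane from anti-Markovnikov hydroboration transmetalates to the furylpalladium bromide, attaches the furan through C3 without touching the stereocentre.

**Step 14**
Reactants: 22 (S)-tert-butyl{[5-(furan-3-yl)-2-methylpentyl]oxy}dimethylsilane
Product: 23 (S)-5-(furan-3-yl)-2-methylpentan-1-ol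
Conditions: Bu4NF, THF, 0 °C to rt
Reagents that add atoms: none
Why: Fluoride-mediated desilylation is selective for the Si–O bond and harmless to the furan.

**Step 15**
Reactants: 23 (S)-5-(furan-3-yl)-2-methylpentan-1-ol
Product: 24 (S)-5-(furan-3-yl)-2-methylpentanal
Conditions: Dess–Martin periodinane, NaHCO3, CH2Cl2, 0 °C to rt; used crude
Reagents that add atoms: none
Why: Buffered Dess–Martin oxidation stops at the aldehyde under near-neutral conditions that neither epimerise the α-methyl centre nor oxidise the furan.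

**Step 16**
Reactants: 24 (S)-5-(furan-3-yl)-2-methylpentanal
Product: 25 (S)-3-(4-methylhex-5-yn-1-yl)furan
Conditions: dimethyl (1-diazo-2-oxopropyl)phosphonate, K2CO3, MeOH, 0 °C to rt
Reagents that add atoms: dimethyl (1-diazo-2-oxopropyl)phosphonate CC(=O)C(=[N+]=[N-])P(=O)(OC)OC
Why: Ohira–Bestmann (Seyferth–Gilbert) homologation converts the aldehyde into the terminal alkyne under carbonate/methanol conditions mild enough to leave the α-stereocentre essentially unepimerised.

**Step 17**
Reactants: 25 (S)-3-(4-methylhex-5-yn-1-yl)furan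
Product: 26 2-[(1E,3S)-6-(furan-3-yl)-3-methylhex-1-en-1-yl]-4,4,5,5-tetramethyl-1,3,2-dioxaborolane
Conditions: pinacolborane (1.3 equiv), Cp2Zr(H)Cl (10 mol%), Et3N (10 mol%), neat, 50 °C
Reagents that add atoms: pinacolborane CC1(C)OBOC1(C)C
Why: Zirconium-catalysed hydroboration of the terminal alkyne is a syn, anti-Markovnikov addition that gives only the (E)-alkenylboronate.

**Step 18**
Reactants: 15 tert-butyl{[(2R,6E)-7-iodo-2,6-dimethylhept-6-en-1-yl]oxy}dimethylsilane; 26 2-[(1E,3S)-6-(furan-3-yl)-3-methylhex-1-en-1-yl]-4,4,5,5-tetramethyl-1,3,2-dioxaborolane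
Product: 27 tert-butyl{[(2R,6E,8E,10S)-13-(furan-3-yl)-2,6,10-trimethyltrideca-6,8-dien-1-yl]oxy}dimethylsilane
Conditions: PdCl2(dppf) (5 mol%), 3 M aq. K3PO4, THF/DMF, degassed, rt to 45 °C
Reagents that add atoms: none
Why: Suzuki–Miyaura coupling proceeds with retention at both sp2 carbons, so the (6E,8E)-diene geometry is fixed by the two stereodefined alkyne additions.

**Step 19**
Reactants: 27 tert-butyl{[(2R,6E,8E,10S)-13-(furan-3-yl)-2,6,10-trimethyltrideca-6,8-dien-1-yl]oxy}dimethylsilane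
Product: 28 (2R,6E,8E,10S)-13-(furan-3-yl)-2,6,10-trimethyltrideca-6,8-dien-1-ol
Conditions: Bu4NF, THF, 0 °C to rt
Reagents that add atoms: none
Why: Fluoride desilylation frees the primary alcohol without affecting the diene or furan.

**Step 20**
Reactants: 28 (2R,6E,8E,10S)-13-(furan-3-yl)-2,6,10-trimethyltrideca-6,8-dien-1-ol
Product: 29 (2R,6E,8E,10S)-13-(furan-3-yl)-2,6,10-trimethyltrideca-6,8-dienal
Conditions: Dess–Martin periodinane, NaHCO3, CH2Cl2, 0 °C; used crude at once
Reagents that add atoms: none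
Why: Buffered Dess–Martin oxidation gives the α-methyl aldehyde without epimerisation and without attacking the electron-rich diene or furan.

**Step 21**
Reactants: 4 4-methoxy-3-methylfuran-2(5H)-one (1.6 equiv); 29 (2R,6E,8E,10S)-13-(furan-3-yl)-2,6,10-trimethyltrideca-6,8-dienal
Product: 31 5-[(2R,6E,8E,10S)-13-(furan-3-yl)-1-hydroxy-2,6,10-trimethyltrideca-6,8-dien-1-yl]-4-methoxy-3-methylfuran-2(5H)-one as a diastereomer mixture, via lithium 4-methoxy-3-methylfuran-2-olate 30 (not isolated)
Conditions: LiN(iPr)2 (1.5 equiv), THF, −78 °C, 30 min; add 29, −78 °C, 1 h; sat. aq. NH4Cl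
Reagents that add atoms: none
Why: Intermolecular (vinylogous) aldol addition, in which the C5-deprotonated tetronate (an aromatic 2-furanolate) adds through C5 to the aldehyde at −78 °C faster than the α-centre can enolise; the two new stereocentres form unselectively and are destroyed in step 22.

**Step 22**
Reactants: 31 5-[(2R,6E,8E,10S)-13-(furan-3-yl)-1-hydroxy-2,6,10-trimethyltrideca-6,8-dien-1-yl]-4-methoxy-3-methylfuran-2(5H)-one
Product: 33 (5Z)-5-[(2R,6E,8E,10S)-13-(furan-3-yl)-2,6,10-trimethyltrideca-6,8-dien-1-ylidene]-4-methoxy-3-methylfuran-2(5H)-one, via mesylate 32 (not isolated)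
Conditions: MsCl, Et3N, CH2Cl2, 0 °C; then DBU, 0 °C to rt
Reagents that add atoms: none
Why: Mesylation followed by E1cB elimination through the acidic C5–H gives the conjugated 5-ylidene butenolide, the Z isomer (side chain turned away from the 4-methoxy group) being strongly favoured thermodynamically, with any minor E isomer removed by chromatography.

**Step 23**
Reactants: 33 (5Z)-5-[(2R,6E,8E,10S)-13-(furan-3-yl)-2,6,10-trimethyltrideca-6,8-dien-1-ylidene]-4-methoxy-3-methylfuran-2(5H)-one
Product: 34 (5Z)-5-[(2R,6E,8E,10S)-13-(furan-3-yl)-2,6,10-trimethyltrideca-6,8-dien-1-ylidene]-4-hydroxy-3-methylfuran-2(5H)-one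
Conditions: n-PrSLi (from n-PrSH, n-BuLi), HMPA, rt; then cold 0.5 M HCl to pH 3, EtOAc extraction
Reagents that add atoms: none
Why: SN2 O-demethylation, in which the soft thiolate attacks the methyl group of the vinylogous ester and releases the stabilised tetronate anion, is followed by mild acidification that leaves the furan, the diene, the Z-alkene and both stereocentres unchanged.

**Compound list**
1 | ethyl 2-methyl-3-oxobutanoate | CCOC(=O)C(C)C(C)=O | starting material
2 | ethyl 4-bromo-2-methyl-3-oxobutanoate | CCOC(=O)C(C)C(=O)CBr | intermediate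
3 | 4-hydroxy-3-methylfuran-2(5H)-one | CC1=C(O)COC1=O | intermediate
4 | 4-methoxy-3-methylfuran-2(5H)-one | CC1=C(OC)COC1=O | intermediate
5 | (S)-4-benzyl-3-propionyloxazolidin-2-one | CCC(=O)N1[C@@H](Cc2ccccc2)COC1=O | starting material
6 | sodium (Z)-enolate of 5 | C/C=C(\[O-])N1[C@@H](Cc2ccccc2)COC1=O.[Na+] | intermediate
7 | (S)-4-benzyl-3-[(R)-2-methylpent-4-enoyl]oxazolidin-2-one | O=C([C@H](C)CC=C)N1[C@@H](Cc2ccccc2)COC1=O | intermediate
8 | (R)-2-methylpent-4-en-1-ol | OC[C@H](C)CC=C | intermediate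
9 | (R)-tert-butyldimethyl[(2-methylpent-4-en-1-yl)oxy]silane | CC(C)(C)[Si](C)(C)OC[C@H](C)CC=C | intermediate
10 | 9-[(R)-5-(tert-butyldimethylsilyloxy)-4-methylpentyl]-9-borabicyclo[3.3.1]nonane | CC(C)(C)[Si](C)(C)OC[C@H](C)CCCB1C2CCCC1CCC2 | intermediate
11 | (R)-5-(tert-butyldimethylsilyloxy)-4-methylpentan-1-ol | CC(C)(C)[Si](C)(C)OC[C@H](C)CCCO | intermediate
12 | (R)-tert-butyl[(5-iodo-2-methylpentyl)oxy]dimethylsilane | CC(C)(C)[Si](C)(C)OC[C@H](C)CCCI | intermediate
13 | (R)-tert-butyldimethyl[(2-methylhept-6-yn-1-yl)oxy]silane | CC(C)(C)[Si](C)(C)OC[C@H](C)CCCC#C | intermediate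
14 | [(1E,6R)-7-(tert-butyldimethylsilyloxy)-2,6-dimethylhept-1-en-1-yl]dimethylalumane | CC(C)(C)[Si](C)(C)OC[C@H](C)CCC/C(C)=C/[Al](C)C | intermediate
15 | tert-butyl{[(2R,6E)-7-iodo-2,6-dimethylhept-6-en-1-yl]oxy}dimethylsilane | CC(C)(C)[Si](C)(C)OC[C@H](C)CCC/C(C)=C/I | intermediate
16 | (R)-4-benzyl-3-propionyloxazolidin-2-one | CCC(=O)N1[C@H](Cc2ccccc2)COC1=O | starting material
17 | sodium (Z)-enolate of 16 | C/C=C(\[O-])N1[C@H](Cc2ccccc2)COC1=O.[Na+] | intermediate
18 | (R)-4-benzyl-3-[(S)-2-methylpent-4-enoyl]oxazolidin-2-one | O=C([C@@H](C)CC=C)N1[C@H](Cc2ccccc2)COC1=O | intermediate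
19 | (S)-2-methylpent-4-en-1-ol | OC[C@@H](C)CC=C | intermediate
20 | (S)-tert-butyldimethyl[(2-methylpent-4-en-1-yl)oxy]silane | CC(C)(C)[Si](C)(C)OC[C@@H](C)CC=C | intermediate
21 | 9-[(S)-5-(tert-butyldimethylsilyloxy)-4-methylpentyl]-9-borabicyclo[3.3.1]nonane | CC(C)(C)[Si](C)(C)OC[C@@H](C)CCCB1C2CCCC1CCC2 | intermediate
22 | (S)-tert-butyl{[5-(furan-3-yl)-2-methylpentyl]oxy}dimethylsilane | CC(C)(C)[Si](C)(C)OC[C@@H](C)CCCc1ccoc1 | intermediate
23 | (S)-5-(furan-3-yl)-2-methylpentan-1-ol | OC[C@@H](C)CCCc1ccoc1 | intermediate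
24 | (S)-5-(furan-3-yl)-2-methylpentanal | O=C[C@@H](C)CCCc1ccoc1 | intermediate
25 | (S)-3-(4-methylhex-5-yn-1-yl)furan | C#C[C@@H](C)CCCc1ccoc1 | intermediate
26 | 2-[(1E,3S)-6-(furan-3-yl)-3-methylhex-1-en-1-yl]-4,4,5,5-tetramethyl-1,3,2-dioxaborolane | CC1(C)OB(/C=C/[C@@H](C)CCCc2ccoc2)OC1(C)C | intermediate
27 | tert-butyl{[(2R,6E,8E,10S)-13-(furan-3-yl)-2,6,10-trimethyltrideca-6,8-dien-1-yl]oxy}dimethylsilane | CC(C)(C)[Si](C)(C)OC[C@H](C)CCC/C(C)=C/C=C/[C@@H](C)CCCc1ccoc1 | intermediate
28 | (2R,6E,8E,10S)-13-(furan-3-yl)-2,6,10-trimethyltrideca-6,8-dien-1-ol | OC[C@H](C)CCC/C(C)=C/C=C/[C@@H](C)CCCc1ccoc1 | intermediate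
29 | (2R,6E,8E,10S)-13-(furan-3-yl)-2,6,10-trimethyltrideca-6,8-dienal | O=C[C@H](C)CCC/C(C)=C/C=C/[C@@H](C)CCCc1ccoc1 | intermediate
30 | lithium 4-methoxy-3-methylfuran-2-olate | COc1coc([O-])c1C.[Li+] | intermediate
31 | 5-[(2R,6E,8E,10S)-13-(furan-3-yl)-1-hydroxy-2,6,10-trimethyltrideca-6,8-dien-1-yl]-4-methoxy-3-methylfuran-2(5H)-one (diastereomer mixture) | CC1=C(OC)C(OC1=O)C(O)[C@H](C)CCC/C(C)=C/C=C/[C@@H](C)CCCc2ccoc2 | intermediate
32 | methanesulfonate of 31 | CC1=C(OC)C(OC1=O)C(OS(C)(=O)=O)[C@H](C)CCC/C(C)=C/C=C/[C@@H](C)CCCc2ccoc2 | intermediate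
33 | (5Z)-5-[(2R,6E,8E,10S)-13-(furan-3-yl)-2,6,10-trimethyltrideca-6,8-dien-1-ylidene]-4-methoxy-3-methylfuran-2(5H)-one | CC1=C(OC)/C(=C/[C@H](C)CCC/C(C)=C/C=C/[C@@H](C)CCCc2ccoc2)OC1=O | intermediate
34 | (5Z)-5-[(2R,6E,8E,10S)-13-(furan-3-yl)-2,6,10-trimethyltrideca-6,8-dien-1-ylidene]-4-hydroxy-3-methylfuran-2(5H)-one | CC1=C(O)/C(=C/[C@H](C)CCC/C(C)=C/C=C/[C@@H](C)CCCc2ccoc2)OC1=O | target

**Totals**
Total step count: 23. Longest linear sequence: 14 steps (16 → 18 → 19 → 20 → 22 → 23 → 24 → 25 → 26 → 27 → 28 → 29 → 31 → 33 → 34; steps 10–23).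

**Three steps most likely to fail**

Step 13 (B-alkyl Suzuki coupling with 3-bromofuran). The bromide is electron-rich and volatile, so oxidative addition may be slow and the alkylborane may protodeboronate. The fallback sets out from 20 and comes back at 22, replacing the boron coupling by a zinc coupling. Compound 20 is hydroborated as before (21) but oxidised with NaOH/H2O2 to (S)-5-(tert-butyldimethylsilyloxy)-4-methylpentan-1-ol F1. This is converted with PPh3/I2/imidazole into (S)-tert-butyl[(5-iodo-2-methylpentyl)oxy]dimethylsilane F2. Zinc insertion (Zn, LiCl, THF) gives [(S)-5-(tert-butyldimethylsilyloxy)-4-methylpentyl]zinc iodide F3, which is Negishi-coupled with 3-bromofuran (Pd(OAc)2, SPhos, THF, 50 °C) to give 22.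

Step 22 (dehydration to the Z-ylidene). E/Z mixtures or base-induced damage (including epimerisation at the allylic centre) would cost fully assembled material. The fallback sets out from 15 and comes back at 33, moving the aldol/elimination ahead of the diene coupling so that geometry is settled on a small compound. Compound 15 is desilylated (Bu4NF) to (2R,6E)-7-iodo-2,6-dimethylhept-6-en-1-ol F4 and oxidised (Dess–Martin periodinane, NaHCO3) to (2R,6E)-7-iodo-2,6-dimethylhept-6-enal F5. Aldol addition of lithium furanolate 30 gives 5-[(2R,6E)-1-hydroxy-7-iodo-2,6-dimethylhept-6-en-1-yl]-4-methoxy-3-methylfuran-2(5H)-one F6. MsCl/Et3N gives its methanesulfonate F7, and DBU gives (5Z)-5-[(2R,6E)-7-iodo-2,6-dimethylhept-6-en-1-ylidene]-4-methoxy-3-methylfuran-2(5H)-one F8, which is purified to the single Z isomer. Suzuki coupling of F8 with 26 under anhydrous fluoride activation (PdCl2(dppf), CsF, THF, 50 °C) then gives 33.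

Step 23 (thiolate demethylation). The thiolate could add to the cross-conjugated ylidene butenolide or attack C4 instead of the methyl group. The fallback sets out from 3 and comes back at 34, replacing the methyl ether by a fluoride-labile 2-(trimethylsilyl)ethyl ether. Mitsunobu alkylation of 3 (2-(trimethylsilyl)ethanol, PPh3, DIAD, THF) gives 3-methyl-4-[2-(trimethylsilyl)ethoxy]furan-2(5H)-one F9. LiN(iPr)2 at −78 °C gives lithium 3-methyl-4-[2-(trimethylsilyl)ethoxy]furan-2-olate F10, which adds to 29 to give 5-[(2R,6E,8E,10S)-13-(furan-3-yl)-1-hydroxy-2,6,10-trimethyltrideca-6,8-dien-1-yl]-3-methyl-4-[2-(trimethylsilyl)ethoxy]furan-2(5H)-one F11. MsCl/Et3N gives its methanesulfonate F12, and DBU gives (5Z)-5-[(2R,6E,8E,10S)-13-(furan-3-yl)-2,6,10-trimethyltrideca-6,8-dien-1-ylidene]-3-methyl-4-[2-(trimethylsilyl)ethoxy]furan-2(5H)-one F13. Bu4NF in THF at 0 °C followed by mild acidification then releases 34.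

**Further compounds**
F1 | step 13 | (S)-5-(tert-butyldimethylsilyloxy)-4-methylpentan-1-ol | CC(C)(C)[Si](C)(C)OC[C@@H](C)CCCO
F2 | step 13 | (S)-tert-butyl[(5-iodo-2-methylpentyl)oxy]dimethylsilane | CC(C)(C)[Si](C)(C)OC[C@@H](C)CCCI
F3 | step 13 | [(S)-5-(tert-butyldimethylsilyloxy)-4-methylpentyl]zinc iodide | CC(C)(C)[Si](C)(C)OC[C@@H](C)CCC[Zn]I
F4 | step 22 | (2R,6E)-7-iodo-2,6-dimethylhept-6-en-1-ol | OC[C@H](C)CCC/C(C)=C/I
F5 | step 22 | (2R,6E)-7-iodo-2,6-dimethylhept-6-enal | O=C[C@H](C)CCC/C(C)=C/I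
F6 | step 22 | 5-[(2R,6E)-1-hydroxy-7-iodo-2,6-dimethylhept-6-en-1-yl]-4-methoxy-3-methylfuran-2(5H)-one | CC1=C(OC)C(OC1=O)C(O)[C@H](C)CCC/C(C)=C/I
F7 | step 22 | methanesulfonate of F6 | CC1=C(OC)C(OC1=O)C(OS(C)(=O)=O)[C@H](C)CCC/C(C)=C/I
F8 | step 22 | (5Z)-5-[(2R,6E)-7-iodo-2,6-dimethylhept-6-en-1-ylidene]-4-methoxy-3-methylfuran-2(5H)-one | CC1=C(OC)/C(=C/[C@H](C)CCC/C(C)=C/I)OC1=O
F9 | step 23 | 3-methyl-4-[2-(trimethylsilyl)ethoxy]furan-2(5H)-one | CC1=C(OCC[Si](C)(C)C)COC1=O
F10 | step 23 | lithium 3-methyl-4-[2-(trimethylsilyl)ethoxy]furan-2-olate | C[Si](C)(C)CCOc1coc([O-])c1C.[Li+]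
F11 | step 23 | 5-[(2R,6E,8E,10S)-13-(furan-3-yl)-1-hydroxy-2,6,10-trimethyltrideca-6,8-dien-1-yl]-3-methyl-4-[2-(trimethylsilyl)ethoxy]furan-2(5H)-one | CC1=C(OCC[Si](C)(C)C)C(OC1=O)C(O)[C@H](C)CCC/C(C)=C/C=C/[C@@H](C)CCCc2ccoc2
F12 | step 23 | methanesulfonate of F11 | CC1=C(OCC[Si](C)(C)C)C(OC1=O)C(OS(C)(=O)=O)[C@H](C)CCC/C(C)=C/C=C/[C@@H](C)CCCc2ccoc2
F13 | step 23 | (5Z)-5-[(2R,6E,8E,10S)-13-(furan-3-yl)-2,6,10-trimethyltrideca-6,8-dien-1-ylidene]-3-methyl-4-[2-(trimethylsilyl)ethoxy]furan-2(5H)-one | CC1=C(OCC[Si](C)(C)C)/C(=C/[C@H](C)CCC/C(C)=C/C=C/[C@@H](C)CCCc2ccoc2)OC1=O
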